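## Retrosynthetic overview

1. Names used: ring A / pyran A = the tropolone–dihydropyran unit next to the CH–OH, ring B / pyran B = the other one. In pyran A, Cb = benzylic CH2, Cr = the ring A carbon that carries it, Ct = ring-fusion CH, Cq = ring-fusion C(CH3)–O.
2. Key disconnection: Cb–Cr and Ct–Cq are cut together. The precursor is the open-chain bis(enol ether) 30 (2-aryloxy-1-alkene at Cq, methyl enol ether at Ct=Cb); an acid-triggered cationic [4+2] cycloisomerisation of the oxa-Povarov type closes the 11-membered ring and pyran A in one operation.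
3. Enabling feature: in ring A, held as its 2-methoxytropone, the ether oxygen, its ring carbon and the unsubstituted ring carbon Cr (between the O-bearing and the methyl-bearing ring carbons) form a localised cyclic enol ether. The aryloxy oxocarbenium at Cq is therefore a 2-oxonia-diene ending at Cr, and Cr is the only nucleophilic ring carbon ortho to that oxygen.
4. Pyran B and the E-alkene come from a domino Wacker–Heck reaction (24 + 14); ring B is attached by B-alkyl Suzuki coupling; the carbinol carbon and the CH of pyran B come from (S)-5-(hydroxymethyl)butyrolactone 15.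
5. Both troponoid rings come from o-cresol by Birch reduction and dibromocarbene ring expansion. Ring order: tropone rings A and B (steps 1–8), pyran B (step 19), then the 11-membered ring and pyran A together (step 25).

Key step: step 25

Remark (assumption): O-methylation of the unsymmetrical tropolone 7 can also take place at the other tropolone oxygen. The route uses the isomer drawn for 8 (methoxy group on the carbon next to the CH that neighbours the MOM-oxygenated carbon), separated by chromatography; the other isomer can be hydrolysed back to 7.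

## Route

Step 1
Reactants: 1 2-methylphenol
Product: 2 1-(methoxymethoxy)-2-methylbenzene
Conditions: MeOCH2Cl, i-Pr2NEt, CH2Cl2, 0 °C → rt
Reagents that add atoms: chloromethyl methyl ether, COCCl
Why: O-alkylation of the phenol (MOM protection); the acetal survives dissolving-metal reduction and later becomes an acid-labile group on the vinylogous acid oxygen.

Step 2
Reactants: 2 1-(methoxymethoxy)-2-methylbenzene
Product: 3 1-(methoxymethoxy)-2-methylcyclohexa-1,4-diene
Conditions: Li, NH3 (l), t-BuOH, THF, −78 °C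
Reagents that add atoms: none
Why: Birch reduction of an aryl ether leaves the alkoxy and alkyl groups on the remaining tetrasubstituted double bond.

Step 3
Reactants: 3 1-(methoxymethoxy)-2-methylcyclohexa-1,4-diene
Product: 4 rac-7,7-dibromo-1-(methoxymethoxy)-6-methylbicyclo[4.1.0]hept-3-ene
Conditions: CHBr3 (1 equiv), KOt-Bu, pentane, 0 °C
Reagents that add atoms: bromoform, BrC(Br)Br
Why: Electrophilic dibromocarbene cyclopropanation should go to the more electron-rich tetrasubstituted enol ether double bond.

Step 4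
Reactants: 4 rac-7,7-dibromo-1-(methoxymethoxy)-6-methylbicyclo[4.1.0]hept-3-ene
Product: 5 7,7-dibromo-1-(methoxymethoxy)-6-methylbicyclo[4.1.0]heptane-3,4-diol (cis-diol, racemic)
Conditions: OsO4 (cat.), N-methylmorpholine N-oxide, acetone/H2O, rt
Reagents that add atoms: N-methylmorpholine N-oxide, C[N+]1([O-])CCOCC1; water, O
Why: Upjohn dihydroxylation of the remaining disubstituted alkene; the diol configuration is irrelevant because both carbons become sp2.

Step 5
Reactants: 5 7,7-dibromo-1-(methoxymethoxy)-6-methylbicyclo[4.1.0]heptane-3,4-diol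
Product: 7 5-bromo-2-hydroxy-4-(methoxymethoxy)-6-methylcyclohepta-2,4,6-trien-1-one, via 1,2-dione 6 (not isolated)
Conditions: DMSO, (CF3CO)2O, CH2Cl2, −78 °C; then Et3N, −78 °C → rt
Reagents that add atoms: none
Why: Swern-type oxidation gives the 1,2-dione, whose enol undergoes base-induced electrocyclic opening of the gem-dibromocyclopropane with loss of HBr (ring expansion of the Banwell type) to the aromatic 5-bromotropolone.

Step 6
Reactants: 7 5-bromo-2-hydroxy-4-(methoxymethoxy)-6-methylcyclohepta-2,4,6-trien-1-one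
Product: 8 5-bromo-2-methoxy-4-(methoxymethoxy)-6-methylcyclohepta-2,4,6-trien-1-one
Conditions: MeI, K2CO3, acetone, rt
Reagents that add atoms: iodomethane, CI
Why: Williamson O-alkylation of the tropolonate fixes the bond localisation of the tropone (C4=C5 as an enol ether double bond), which step 25 relies on.

Step 7
Reactants: 8 5-bromo-2-methoxy-4-(methoxymethoxy)-6-methylcyclohepta-2,4,6-trien-1-one
Product: 9 5-bromo-4-hydroxy-2-methoxy-6-methylcyclohepta-2,4,6-trien-1-one
Conditions: HCl (cat.), MeOH, 0 °C → rt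
Reagents that add atoms: none
Why: Acid-catalysed acetal exchange; the MOM group on the vinylogous acid oxygen behaves like a MOM ester and should leave much faster than the methyl ether.

Step 8
Reactants: 9 5-bromo-4-hydroxy-2-methoxy-6-methylcyclohepta-2,4,6-trien-1-one
Product: 10 4-hydroxy-2-methoxy-6-methylcyclohepta-2,4,6-trien-1-one
Conditions: Pd(PPh3)4 (cat.), HCO2Na, DMF, 80 °C
Reagents that add atoms: none
Why: Palladium-catalysed transfer hydrodehalogenation with formate removes the bromine (needed only for ring B) without hydrogenating the tropone.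

Step 9
Reactants: 11 methyl 3,3-dimethylpent-4-enoate
Product: 12 3,3-dimethylpent-4-enal
Conditions: i-Bu2AlH, CH2Cl2, −78 °C
Reagents that add atoms: none
Why: Partial reduction of the ester; the tetrahedral aluminium hemiacetal is stable at −78 °C.

Step 10
Reactants: 12 3,3-dimethylpent-4-enal
Product: 14 6,6-dimethoxy-3,3-dimethylhex-1-ene, via enol ether 13 (not isolated)
Conditions: MeOCH2PPh3Cl, KOt-Bu, THF, 0 °C; then MeOH, pyridinium p-toluenesulfonate, rt
Reagents that add atoms: (methoxymethyl)triphenylphosphonium chloride, COC[P+](c1ccccc1)(c1ccccc1)c1ccccc1.[Cl-]; methanol, CO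
Why: Wittig methoxymethylenation (one-carbon homologation) followed by acid-catalysed addition of methanol; the acetal masks the enol ether until step 24.

Step 11
Reactants: 15 (S)-5-(hydroxymethyl)dihydrofuran-2(3H)-one
Product: 16 (S)-5-[(tert-butyldimethylsilyloxy)methyl]dihydrofuran-2(3H)-one
Conditions: t-BuMe2SiCl, imidazole, DMF, rt
Reagents that add atoms: tert-butyldimethylsilyl chloride, CC(C)(C)[Si](C)(C)Cl
Why: Standard silylation of the primary alcohol; the bulky group later directs the enolate alkylation.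

Step 12
Reactants: 16 (S)-5-[(tert-butyldimethylsilyloxy)methyl]dihydrofuran-2(3H)-one
Product: 17 (3S,5S)-3-[(benzyloxy)methyl]-5-[(tert-butyldimethylsilyloxy)methyl]dihydrofuran-2(3H)-one (trans)
Conditions: LiN(i-Pr)2, THF, −78 °C; BnOCH2Cl, −78 → −40 °C
Reagents that add atoms: benzyl chloromethyl ether, ClCOCc1ccccc1
Why: Alkylation of the lithium lactone enolate on the face anti to the C5 substituent (1,3-induction) should give mainly the trans lactone and sets the CH stereocentre of pyran B.

Step 13
Reactants: 17 (3S,5S)-3-[(benzyloxy)methyl]-5-[(tert-butyldimethylsilyloxy)methyl]dihydrofuran-2(3H)-one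
Product: 18 (3S,5S)-3-[(benzyloxy)methyl]-6-(tert-butyldimethylsilyloxy)-5-hydroxyhexan-2-one
Conditions: MeLi (1.05 equiv), THF, −78 °C; sat. aq. NH4Cl
Reagents that add atoms: methyllithium, [Li]C
Why: Single addition of MeLi to a γ-lactone; the tetrahedral intermediate persists at −78 °C and collapses to the γ-hydroxy methyl ketone on work-up.

Step 14
Reactants: 18 (3S,5S)-3-[(benzyloxy)methyl]-6-(tert-butyldimethylsilyloxy)-5-hydroxyhexan-2-one
Product: 19 (3S,5S)-3-[(benzyloxy)methyl]-6-(tert-butyldimethylsilyloxy)-5-(triisopropylsilyloxy)hexan-2-one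
Conditions: i-Pr3SiOTf, 2,6-lutidine, CH2Cl2, −78 → 0 °C
Reagents that add atoms: triisopropylsilyl trifluoromethanesulfonate, CC(C)[Si](C(C)C)(C(C)C)OS(=O)(=O)C(F)(F)F
Why: Silylation of the secondary alcohol with a group that outlasts the later removal of the primary silyl ether.

Step 15
Reactants: 19 (3S,5S)-3-[(benzyloxy)methyl]-6-(tert-butyldimethylsilyloxy)-5-(triisopropylsilyloxy)hexan-2-one
Product: 20 (2R,4S)-1-(benzyloxy)-5-(tert-butyldimethylsilyloxy)-2-(prop-1-en-2-yl)-4-(triisopropylsilyloxy)pentane
Conditions: Zn, CH2Br2, TiCl4, THF/CH2Cl2, 0 °C → rt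
Reagents that add atoms: dibromomethane, BrCBr
Why: Takai–Lombardo methylenation is non-basic, so the α-stereocentre and the β-benzyloxy group of the ketone should survive.

Step 16
Reactants: 20 (2R,4S)-1-(benzyloxy)-5-(tert-butyldimethylsilyloxy)-2-(prop-1-en-2-yl)-4-(triisopropylsilyloxy)pentane
Product: 21 (2R,4S)-5-(tert-butyldimethylsilyloxy)-2-(prop-1-en-2-yl)-4-(triisopropylsilyloxy)pentan-1-ol
Conditions: Li, 4,4'-di-tert-butylbiphenyl, THF, −78 °C
Reagents that add atoms: none
Why: Dissolving-metal debenzylation (electron transfer from the arene radical anion) leaves the isolated alkene and both silyl ethers intact.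

Step 17
Reactants: 21 (2R,4S)-5-(tert-butyldimethylsilyloxy)-2-(prop-1-en-2-yl)-4-(triisopropylsilyloxy)pentan-1-ol
Product: 22 (2R,4S)-5-(tert-butyldimethylsilyloxy)-1-iodo-2-(prop-1-en-2-yl)-4-(triisopropylsilyloxy)pentane
Conditions: I2, PPh3, imidazole, CH2Cl2, 0 °C
Reagents that add atoms: iodine, II
Why: Appel-type iodination of the primary alcohol.

Step 18
Reactants: 22 (2R,4S)-5-(tert-butyldimethylsilyloxy)-1-iodo-2-(prop-1-en-2-yl)-4-(triisopropylsilyloxy)pentane; 9 5-bromo-4-hydroxy-2-methoxy-6-methylcyclohepta-2,4,6-trien-1-one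
Product: 24 4-hydroxy-2-methoxy-6-methyl-5-[(2R,4S)-5-(tert-butyldimethylsilyloxy)-2-(prop-1-en-2-yl)-4-(triisopropylsilyloxy)pentyl]cyclohepta-2,4,6-trien-1-one, via borinate 23 (not isolated)
Conditions: t-BuLi, Et2O, −78 °C, then B-methoxy-9-borabicyclo[3.3.1]nonane, THF, −78 °C → rt; then 9, Pd(dppf)Cl2, AsPh3, Cs2CO3, DMF/H2O, rt → 50 °C
Reagents that add atoms: none
Why: Lithium–iodine exchange, boron ate-complex formation and B-alkyl Suzuki–Miyaura coupling join ring B at its brominated carbon; the nucleophile-sensitive tropone is introduced only after all organolithium steps on the chain.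

Step 19
Reactants: 24 ring B hydroxytropone with the isopropenyl side chain; 14 6,6-dimethoxy-3,3-dimethylhex-1-ene
Product: 25 pyran B compound: 2-methoxytropone-fused 2H-chroman-type ring with an (R)-quaternary carbon bearing methyl and the (E)-7,7-dimethoxy-4,4-dimethylhept-2-en-1-yl chain, and an (R)-CH bearing the (S)-3-(tert-butyldimethylsilyloxy)-2-(triisopropylsilyloxy)propyl chain
Conditions: Pd(O2CCF3)2 (10 mol %), (S,S)-Bn-BOXAX (40 mol %), p-benzoquinone (4 equiv), 14 (5 equiv), CH2Cl2, rt
Reagents that add atoms: none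
Why: Domino Wacker–Heck reaction: 6-exo oxypalladation of the 1,1-disubstituted alkene by the ring B hydroxyl gives a neopentyl-type alkylpalladium without β-hydrogen, which inserts the terminal alkene of 14 and β-hydride eliminates to the E-alkene (the quaternary carbon blocks any other elimination); the quaternary stereocentre is set by ligand-controlled enantioface selection, (S,S)-Bn-BOXAX being the ligand enantiomer expected to give 2-methyl-2-alkylchromans of the natural vitamin E configuration, which is the spatial arrangement needed here.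

Step 20
Reactants: 25 pyran B compound with both silyl ethers
Product: 26 primary alcohol of 25 (tert-butyldimethylsilyl group removed, triisopropylsilyl ether kept)
Conditions: HF·pyridine, pyridine, THF, 0 °C
Reagents that add atoms: none
Why: Buffered fluoride desilylation is selective for the primary tert-butyldimethylsilyl ether over the hindered secondary triisopropylsilyl ether.

Step 21
Reactants: 26 primary alcohol
Product: 27 α-(triisopropylsilyloxy) aldehyde
Conditions: Dess–Martin periodinane, NaHCO3, CH2Cl2, 0 °C → rt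
Reagents that add atoms: none
Why: Dess–Martin oxidation under buffered conditions keeps the α-stereocentre and the acetal intact.

Step 22
Reactants: 27 α-(triisopropylsilyloxy) aldehyde
Product: 28 terminal alkyne with the (S)-2-(triisopropylsilyloxy)but-3-yn-1-yl side chain
Conditions: dimethyl (1-diazo-2-oxopropyl)phosphonate, K2CO3, MeOH, 0 °C → rt
Reagents that add atoms: dimethyl (1-diazo-2-oxopropyl)phosphonate, CC(=O)C(=[N+]=[N-])P(=O)(OC)OC
Why: Seyferth–Gilbert homologation with the Ohira–Bestmann reagent; methoxide exchange at the methoxytropone is degenerate.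

Step 23
Reactants: 28 terminal alkyne; 10 4-hydroxy-2-methoxy-6-methylcyclohepta-2,4,6-trien-1-one
Product: 29 aryloxyalkene: side chain (S)-3-[(6-methoxy-3-methyl-5-oxocyclohepta-1,3,6-trien-1-yl)oxy]-2-(triisopropylsilyloxy)but-3-en-1-yl
Conditions: 10 (1.5 equiv), [(t-Bu)2(2-biphenylyl)P]Au(NCMe)SbF6 (5 mol %), toluene, 4 Å MS, 40 °C
Reagents that add atoms: none
Why: Gold-catalysed Markovnikov hydro-oxy addition of the vinylogous acid OH of 10 to the terminal alkyne, as known for carboxylic acids and phenols, gives the 2-aryloxy-1-alkene.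

Step 24
Reactants: 29 aryloxyalkene with dimethyl acetal
Product: 30 bis(enol ether): acetal of 29 converted into the methyl enol ether (E/Z mixture), chain end (E)-7-methoxy-4,4-dimethylhepta-2,6-dien-1-yl
Conditions: Me3SiOTf, i-Pr2NEt, CH2Cl2, −20 → 0 °C
Reagents that add atoms: none
Why: Gassman-type elimination of methanol from a dimethyl acetal under basic conditions, which leave the aryloxyalkene and the silyl ether untouched.

Step 25
Reactants: 30 bis(enol ether)
Product: 31 macrocycle: bis(O-methyl), O-triisopropylsilyl derivative of the target that carries a methoxy group on Cb (epimer mixture at Cb)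
Conditions: HNTf2 (10 mol %), CH2Cl2/(CF3)2CHOH 9:1, 4 Å MS, slow addition of 30 to 1 mM, −20 °C → rt
Reagents that add atoms: none
Why: Proposed new method: the acid, relayed by the tropone carbonyls, protonates the terminal carbon of the 2-aryloxy-1-alkene and gives an O-aryl oxocarbenium ion at Cq, a cationic 2-oxonia-diene (Cr=C–O+=Cq); the nucleophilic carbon Ct of the tethered methyl enol ether attacks Cq (11-exo-trig closure of the carbocycle, Mukaiyama–Prins type), and the new oxocarbenium at Cb is trapped by Cr of ring A (six-membered closure, Friedel–Crafts type) with loss of the proton, so the whole is a stepwise cationic [4+2] cycloisomerisation. The closest known reactions are the oxa-Povarov reaction of aryl oxocarbenium ions with enol ethers to 4-alkoxychromans and Prins-type macrocyclisations; new are the troponoid aryl group and the 11-membered ring closure in the first bond formation. Cq should be set by Felkin–Anh attack anti to the C–O(silyl) bond of the neighbouring carbinol carbon, and Ct by the transition state in which the chain carbon on Ct lies anti to the Cq–O(aryl) bond and away from ring A, which gives the trans ring fusion; the configuration at Cb is of no consequence. The step needs chemoselectivity (protonation of the methyl enol ether is reversible and unproductive at 1 mM, and a substoichiometric acid leaves most tropone rings unprotonated) and regioselectivity at ring A, secured by the 2-methoxytropone bond localisation: attack at Cr gives a 1,3-dioxygenated allyl cation, attack at the other ortho carbon an α-keto cation.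

Step 26
Reactants: 31 macrocycle with methoxy group on Cb
Product: 32 O-triisopropylsilyl bis(O-methyl) ether of the target
Conditions: Et3SiH, CF3CO2H, CH2Cl2, −20 → 0 °C
Reagents that add atoms: none
Why: Ionic hydrogenation: the benzylic methyl ether ionises to an ortho-quinone-methide-type cation that takes hydride from the silane, as for 4-alkoxychromans; both Cb epimers converge.

Step 27
Reactants: 32 O-triisopropylsilyl bis(O-methyl) ether of the target
Product: 34 target (CNP0283947.4), via dimethyl ether 33 (not isolated)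
Conditions: Bu4NF, THF, rt → 40 °C; then LiOH, H2O/MeOH, 50 °C; then 1 M HCl to pH 4
Reagents that add atoms: lithium hydroxide, [Li+].[OH-]
Why: Fluoride desilylation, then hydroxide addition–elimination at the methoxy-bearing carbon of each 2-methoxytropone (classical hydrolysis of tropolone methyl ethers); no stereocentre is touched.

## Compound list

1 | 2-methylphenol | Cc1ccccc1O | starting material
2 | 1-(methoxymethoxy)-2-methylbenzene | COCOc1ccccc1C | intermediate
3 | 1-(methoxymethoxy)-2-methylcyclohexa-1,4-diene | COCOC1=C(C)CC=CC1 | intermediate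
4 | rac-7,7-dibromo-1-(methoxymethoxy)-6-methylbicyclo[4.1.0]hept-3-ene | COCOC12CC=CCC1(C)C2(Br)Br | intermediate
5 | 7,7-dibromo-1-(methoxymethoxy)-6-methylbicyclo[4.1.0]heptane-3,4-diol (cis-diol, racemic) | COCOC12CC(O)C(O)CC1(C)C2(Br)Br | intermediate
6 | 7,7-dibromo-1-(methoxymethoxy)-6-methylbicyclo[4.1.0]heptane-3,4-dione (not isolated) | COCOC12CC(=O)C(=O)CC1(C)C2(Br)Br | intermediate
7 | 5-bromo-2-hydroxy-4-(methoxymethoxy)-6-methylcyclohepta-2,4,6-trien-1-one | O=C1C(O)=CC(OCOC)=C(Br)C(C)=C1 | intermediate
8 | 5-bromo-2-methoxy-4-(methoxymethoxy)-6-methylcyclohepta-2,4,6-trien-1-one | O=C1C(OC)=CC(OCOC)=C(Br)C(C)=C1 | intermediate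
9 | 5-bromo-4-hydroxy-2-methoxy-6-methylcyclohepta-2,4,6-trien-1-one (ring B building block) | O=C1C(OC)=CC(O)=C(Br)C(C)=C1 | intermediate
10 | 4-hydroxy-2-methoxy-6-methylcyclohepta-2,4,6-trien-1-one (ring A building block) | O=C1C(OC)=CC(O)=CC(C)=C1 | intermediate
11 | methyl 3,3-dimethylpent-4-enoate | C=CC(C)(C)CC(=O)OC | starting material
12 | 3,3-dimethylpent-4-enal | C=CC(C)(C)CC=O | intermediate
13 | 6-methoxy-3,3-dimethylhexa-1,5-diene (E/Z, not isolated) | C=CC(C)(C)CC=COC | intermediate
14 | 6,6-dimethoxy-3,3-dimethylhex-1-ene | C=CC(C)(C)CCC(OC)OC | intermediate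
15 | (S)-5-(hydroxymethyl)dihydrofuran-2(3H)-one | O=C1CC[C@@H](CO)O1 | starting material
16 | (S)-5-[(tert-butyldimethylsilyloxy)methyl]dihydrofuran-2(3H)-one | O=C1CC[C@@H](CO[Si](C)(C)C(C)(C)C)O1 | intermediate
17 | (3S,5S)-3-[(benzyloxy)methyl]-5-[(tert-butyldimethylsilyloxy)methyl]dihydrofuran-2(3H)-one | O=C1[C@H](COCc2ccccc2)C[C@@H](CO[Si](C)(C)C(C)(C)C)O1 | intermediate
18 | (3S,5S)-3-[(benzyloxy)methyl]-6-(tert-butyldimethylsilyloxy)-5-hydroxyhexan-2-one | CC(=O)[C@H](COCc1ccccc1)C[C@H](O)CO[Si](C)(C)C(C)(C)C | intermediate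
19 | (3S,5S)-3-[(benzyloxy)methyl]-6-(tert-butyldimethylsilyloxy)-5-(triisopropylsilyloxy)hexan-2-one | CC(=O)[C@H](COCc1ccccc1)C[C@H](O[Si](C(C)C)(C(C)C)C(C)C)CO[Si](C)(C)C(C)(C)C | intermediate
20 | (2R,4S)-1-(benzyloxy)-5-(tert-butyldimethylsilyloxy)-2-(prop-1-en-2-yl)-4-(triisopropylsilyloxy)pentane | C=C(C)[C@H](COCc1ccccc1)C[C@H](O[Si](C(C)C)(C(C)C)C(C)C)CO[Si](C)(C)C(C)(C)C | intermediate
21 | (2R,4S)-5-(tert-butyldimethylsilyloxy)-2-(prop-1-en-2-yl)-4-(triisopropylsilyloxy)pentan-1-ol | C=C(C)[C@H](CO)C[C@H](O[Si](C(C)C)(C(C)C)C(C)C)CO[Si](C)(C)C(C)(C)C | intermediate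
22 | (2R,4S)-5-(tert-butyldimethylsilyloxy)-1-iodo-2-(prop-1-en-2-yl)-4-(triisopropylsilyloxy)pentane | C=C(C)[C@H](CI)C[C@H](O[Si](C(C)C)(C(C)C)C(C)C)CO[Si](C)(C)C(C)(C)C | intermediate
23 | lithium B-methoxy-B-alkyl-9-borabicyclo[3.3.1]nonane ate complex derived from 22 (not isolated) | [Li+].CO[B-]1(C[C@@H](C(C)=C)C[C@H](O[Si](C(C)C)(C(C)C)C(C)C)CO[Si](C)(C)C(C)(C)C)C2CCCC1CCC2 | intermediate
24 | 4-hydroxy-2-methoxy-6-methyl-5-[(2R,4S)-5-(tert-butyldimethylsilyloxy)-2-(prop-1-en-2-yl)-4-(triisopropylsilyloxy)pentyl]cyclohepta-2,4,6-trien-1-one | C=C(C)[C@H](CC1=C(O)C=C(OC)C(=O)C=C1C)C[C@H](O[Si](C(C)C)(C(C)C)C(C)C)CO[Si](C)(C)C(C)(C)C | intermediate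
25 | pyran B compound: methoxytropone-fused dihydropyran, (R)-C(CH3) with (E)-7,7-dimethoxy-4,4-dimethylhept-2-en-1-yl chain, (R)-CH with (S)-3-(tert-butyldimethylsilyloxy)-2-(triisopropylsilyloxy)propyl chain | COC1=CC2=C(C[C@H](C[C@H](O[Si](C(C)C)(C(C)C)C(C)C)CO[Si](C)(C)C(C)(C)C)[C@@](C)(C/C=C/C(C)(C)CCC(OC)OC)O2)C(C)=CC1=O | intermediate
26 | primary alcohol from 25 | COC1=CC2=C(C[C@H](C[C@H](O[Si](C(C)C)(C(C)C)C(C)C)CO)[C@@](C)(C/C=C/C(C)(C)CCC(OC)OC)O2)C(C)=CC1=O | intermediate
27 | aldehyde from 26 | COC1=CC2=C(C[C@H](C[C@H](O[Si](C(C)C)(C(C)C)C(C)C)C=O)[C@@](C)(C/C=C/C(C)(C)CCC(OC)OC)O2)C(C)=CC1=O | intermediate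
28 | terminal alkyne from 27 | COC1=CC2=C(C[C@H](C[C@H](O[Si](C(C)C)(C(C)C)C(C)C)C#C)[C@@](C)(C/C=C/C(C)(C)CCC(OC)OC)O2)C(C)=CC1=O | intermediate
29 | aryloxyalkene carrying ring A (acetal end) | COC1=CC2=C(C[C@H](C[C@H](O[Si](C(C)C)(C(C)C)C(C)C)C(=C)OC3=CC(C)=CC(=O)C(OC)=C3)[C@@](C)(C/C=C/C(C)(C)CCC(OC)OC)O2)C(C)=CC1=O | intermediate
30 | bis(enol ether), precursor of the key step (enol ether E/Z) | COC1=CC2=C(C[C@H](C[C@H](O[Si](C(C)C)(C(C)C)C(C)C)C(=C)OC3=CC(C)=CC(=O)C(OC)=C3)[C@@](C)(C/C=C/C(C)(C)CC=COC)O2)C(C)=CC1=O | intermediate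
31 | macrocycle: bis(O-methyl), O-triisopropylsilyl target with methoxy group on Cb (epimers at Cb) | CC1=CC(=O)C(OC)=CC2=C1C(OC)[C@H]1CC(C)(C)/C=C/C[C@@]3(C)OC4=C(C[C@@H]3C[C@H](O[Si](C(C)C)(C(C)C)C(C)C)[C@]1(C)O2)C(C)=CC(=O)C(OC)=C4 | intermediate
32 | O-triisopropylsilyl bis(O-methyl) ether of the target | CC1=CC(=O)C(OC)=CC2=C1C[C@H]1CC(C)(C)/C=C/C[C@@]3(C)OC4=C(C[C@@H]3C[C@H](O[Si](C(C)C)(C(C)C)C(C)C)[C@]1(C)O2)C(C)=CC(=O)C(OC)=C4 | intermediate
33 | bis(O-methyl) ether of the target (not isolated) | CC1=CC(=O)C(OC)=CC2=C1C[C@H]1CC(C)(C)/C=C/C[C@@]3(C)OC4=C(C[C@@H]3C[C@H](O)[C@]1(C)O2)C(C)=CC(=O)C(OC)=C4 | intermediate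
34 | CNP0283947.4 | Cc1cc(=O)c(O)cc2c1C[C@H]1CC(C)(C)/C=C/C[C@@]3(C)Oc4cc(O)c(=O)cc(C)c4C[C@@H]3C[C@H](O)[C@]1(C)O2 | target

## Step count and risks

Total step count: 27. Longest linear sequence: 17 steps (15 → 34, steps 11–27; the branch 1 → 9 → 24 → 34, steps 1–7 and 18–27, is equally long).

Steps most likely to fail:

1. Step 25 (Proposed new method). The first C–C bond formation has to close an 11-membered ring; at the cation stage intermolecular attack (oligomerisation) or loss of the proton back to the enol ethers may outrun it, and binding of the acid to the tropone carbonyls may make C-protonation of the aryloxyalkene too slow. The fallback separates fragment union from macrocyclisation; it sets out from 24 and comes back at 31. The oxidative cyclisation of 24 is run with ethene as the Heck acceptor and should give allyl compound F1. F1 is taken through the operations of steps 20–23 (HF·pyridine; Dess–Martin periodinane; Ohira–Bestmann reagent; gold-catalysed addition of 10) via primary alcohol F2, aldehyde F3 and terminal alkyne F4 to aryloxyalkene F5. An intermolecular oxa-Povarov reaction of F5 with an excess of isolated enol ether 13 (HNTf2 cat., CH2Cl2, −40 °C) builds pyran A without a ring-size penalty and gives diene F6. Ring-closing metathesis of F6 (second-generation Grubbs catalyst, toluene, 80 °C, 1 mM) closes the 11-membered ring at the disubstituted alkene and gives 31.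

2. Step 19. Carbopalladation of the hindered, unactivated alkene 14 by the neopentyl-type alkylpalladium intermediate may be slow, so that protodepalladation or reversal of the oxypalladation takes over; the neighbouring stereocentre may also erode the facial selectivity of the oxypalladation. The fallback sets out from 24 and comes back at 25: the same oxidative cyclisation with ethene (1 atm) as the small, unhindered acceptor gives allyl compound F1, and cross-metathesis of F1 with an excess of 14 (second-generation Hoveyda–Grubbs catalyst, CH2Cl2, 40 °C) forms the E-alkene of 25.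

3. Step 23. C-attack of the troponoid nucleophile (hydroarylation) or hydration of the gold-activated alkyne may compete with Markovnikov O-addition. The fallback sets out from 28 and comes back at 29: copper-catalysed Markovnikov hydroboration of the terminal alkyne (CuCl, N-heterocyclic carbene ligand, NaOt-Bu, bis(pinacolato)diboron, MeOH) gives 1,1-disubstituted alkenylboronate F7, and Chan–Lam–Evans coupling of F7 with 10 (Cu(OAc)2, pyridine, air, 4 Å MS, CH2Cl2) gives 29.

## Further compounds

F1 | step 19 | allyl compound: pyran B compound as 25 with a prop-2-en-1-yl group on the quaternary carbon | COC1=CC2=C(C[C@H](C[C@H](O[Si](C(C)C)(C(C)C)C(C)C)CO[Si](C)(C)C(C)(C)C)[C@@](C)(CC=C)O2)C(C)=CC1=O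
F2 | step 25 | primary alcohol from F1 | COC1=CC2=C(C[C@H](C[C@H](O[Si](C(C)C)(C(C)C)C(C)C)CO)[C@@](C)(CC=C)O2)C(C)=CC1=O
F3 | step 25 | aldehyde from F2 | COC1=CC2=C(C[C@H](C[C@H](O[Si](C(C)C)(C(C)C)C(C)C)C=O)[C@@](C)(CC=C)O2)C(C)=CC1=O
F4 | step 25 | terminal alkyne from F3 | COC1=CC2=C(C[C@H](C[C@H](O[Si](C(C)C)(C(C)C)C(C)C)C#C)[C@@](C)(CC=C)O2)C(C)=CC1=O
F5 | step 25 | aryloxyalkene carrying ring A and the allyl group | COC1=CC2=C(C[C@H](C[C@H](O[Si](C(C)C)(C(C)C)C(C)C)C(=C)OC3=CC(C)=CC(=O)C(OC)=C3)[C@@](C)(CC=C)O2)C(C)=CC1=O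
F6 | step 25 | diene with pyran A formed: Ct carries the 2,2-dimethylbut-3-en-1-yl group, Cb a methoxy group, pyran B the allyl group | CC1=CC(=O)C(OC)=CC2=C1C(OC)[C@@H](CC(C)(C)C=C)[C@@](C)(O2)[C@@H](O[Si](C(C)C)(C(C)C)C(C)C)C[C@H]3CC4=C(O[C@]3(C)CC=C)C=C(OC)C(=O)C=C4C
F7 | step 23 | 1,1-disubstituted alkenyl pinacol boronate from 28 | COC1=CC2=C(C[C@H](C[C@H](O[Si](C(C)C)(C(C)C)C(C)C)C(=C)B3OC(C)(C)C(C)(C)O3)[C@@](C)(C/C=C/C(C)(C)CCC(OC)OC)O2)C(C)=CC1=O
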